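Follow one living end through the run and count the monomer units it adds.

| flask | free monomer | initiator | impurity | time |
|---|---|---|---|---|
| zeta | 19 mM | 0.38 mM | 63 µM | 50 h |
| gamma | 19 mM | 0.38 mM | 250 µM | 50 h |

1. which of the two ends with the longer chains by the average number of monomer units in a chain (chains begun, living or dead) ("neither" if they lie within 10%) (zeta / gamma / neither)
2. average number of monomer units in a chain (chains begun, living or dead) at the end, zeta
3. average number of monomer units in a chain (chains begun, living or dead) at the end, gamma

- the average divides the monomer in chains by the number of chains begun, living and dead together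
- run time (zeta): 50 h

A living end adds free monomer at 0.0258 M⁻¹ s⁻¹ times the free monomer present, so at the charge of 19 mM it would add 88.2 units in 50 h. Factors cut this pace. The back-step removes units at 6.11 × 10⁻⁵ s⁻¹ per end and balances addition at 2.37 mM of free monomer, the equilibrium monomer concentration, which leaves a factor 0.875. Ends die at 6.96 × 10⁻⁶ s⁻¹, which leaves a factor 0.570 on average over the run.

A further factor depends on the count of ends. Free monomer falls by its forward step at 0.0258 M⁻¹ s⁻¹ times the living ends, while ends die at 6.96 × 10⁻⁶ s⁻¹, and these two rates cross at the crossing count Lc = 0.270 mM. Below Lc dying is the faster of the two; above it, the fall of free monomer is.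

My reckoning charges each impurity with one initiator, so the chains begun, C, are 0.317 mM in zeta and 0.130 mM in gamma. Zeta thus starts above Lc and gamma below it. With x = (C/Lc) × 0.714, the share of ends dead by the end of the run if they die at 6.96 × 10⁻⁶ s⁻¹, the factor is F = (1 − e⁻ˣ)/x:

zeta: x = 0.839, F = 0.677, length 29.8

gamma: x = 0.344, F = 0.846, length 37.3

Dying on monomer in chains is left out here.

The forecast names gamma, with 27 for zeta and 34 for gamma, lower than my figures, and holds that termination “kills the living ends before that ceiling is reached”.

The simulation gives gamma as the longer, with 26.9 for zeta and 33.8 for gamma.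

    free monomer + initiator → living end + monomer in chains (k1 = 0.0648 M⁻¹ s⁻¹)
    free monomer + living end → monomer in chains + living end, rate k2*[living end]*[free monomer] (k2 = 0.0258 M⁻¹ s⁻¹)
    monomer in chains + living end → free monomer + living end, rate k3*[living end] as long as [monomer in chains] is above zero (k3 = 6.11 × 10⁻⁵ s⁻¹)
    living end → dead end A (k4 = 6.96 × 10⁻⁶ s⁻¹)
    living end + monomer in chains → dead end B (k5 = 5.52 × 10⁻⁴ M⁻¹ s⁻¹)
    initiator + impurity → spent initiator C (k6 = 17.1 M⁻¹ s⁻¹)

Gamma's greater length comes from its larger impurity charge: with the difference in impurity taken away, so that gamma is charged like zeta, the average falls from 33.8 to 26.9. At the end of the run spent initiator C stood at 0.0623 mM in zeta and 0.222 mM in gamma, so chains begun were 1.18 Lc in zeta and 0.584 Lc in gamma. The neighbour of zeta charged with 0.95 mM of initiator begins 3.29 Lc of chains, and at the end its free monomer stands at 27.2% of the charge, with chains of 15.2 units on average.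

(The constants are invented; the result is computed.)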